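Retrosynthesis: the C2 and C6 acetates are removed first (both oxygens carried as triethylsilyl ethers); then the C7–C8 bond is cut together with the O8–C12 lactone bond, which opens the ten-membered ring and the γ-lactone at once to the open-chain aldehyde/allylic bromide 25; then C7–C11 (Morita–Baylis–Hillman), C6–C7 (dithiane), the epoxide oxygen, C4=C5 and O2–C6 (metathesis, acrylate), C2–C3 (methallylation) and C1–C2/C10–C14 (carboalumination) are cut back to but-3-yn-1-ol.
Enabling feature: C7–C8 is the fusion bond shared by the γ-lactone (O–C8–C7–C11–C12) and the ten-membered carbocycle; C8 is a carbinol carbon and C7 is allylic to the C11=C13 methylene, so the pair is the adduct of a 2-(methoxycarbonyl)allyl metal (C13–C11=C7) with a C8 aldehyde.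
Forward: the chain is built linearly from C8 to C13; a temporary dihydropyranone ring (O2–C2–C3–C4=C5–C6) is closed by metathesis, epoxidised and opened again; the ten-membered ring and the lactone arise together in step 16; desilylation and acetylation end the route.
Stereochemistry: C1=C10 (E) from syn-carboalumination; C2 from Brown methallylation; the cis C3/C6 relationship from the lactone ring and C4/C5 from epoxidation anti to the C2 substituent; C6 from Felkin–Anh addition to the cis-epoxy aldehyde; C7 and C8 in the key step from C6 (A(1,3) strain, attack anti to the silyloxy group) and from the (Z)-allyl chair transition state.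

Key step: step 16

Remark: locants are those of the germacrane skeleton (C1–C10 ring, C11–C13 lactone carbons, C14 on C10, C15 on C4); the target is read as (2S,4R,5S,6S,7R,8R), 1(10)E, with C3 and C6 cis on the epoxide and a cis-fused lactone; CIP letters of intermediates change where substituent priorities change although the spatial arrangement is kept.

Step 1
Reactants: 1 but-3-yn-1-ol
Product: 2 1-[(but-3-yn-1-yloxy)methyl]-4-methoxybenzene
Conditions: NaH, 4-methoxybenzyl chloride, n-Bu4NI (cat.), THF, 0 °C to rt
Reagents that add atoms: 4-methoxybenzyl chloride, COc1ccc(CCl)cc1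
Why: Williamson etherification of the primary alkoxide; the PMB ether carries the future C8 aldehyde oxygen through the route and is later cleaved oxidatively without touching silyl ethers, the epoxide or the allylic bromide.

Step 2
Reactants: 2 1-[(but-3-yn-1-yloxy)methyl]-4-methoxybenzene
Product: 5 (E)-5-[(4-methoxybenzyl)oxy]-3-methylpent-2-en-1-ol, via alkenyldimethylalane 3 (not isolated), via lithium alkenylbutyldimethylalanate 4 (not isolated)
Conditions: Me3Al, Cp2ZrCl2 (0.25 equiv), CH2Cl2, 0 °C to rt; volatiles removed; n-BuLi, THF, −78 °C; (CH2O)n, −78 °C to rt; aq. KNaC4H4O6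
Reagents that add atoms: trimethylaluminium, C[Al](C)C; paraformaldehyde (reacting as formaldehyde), C=O
Why: Negishi zirconium-catalysed carboalumination adds methyl and aluminium syn across the terminal alkyne (methyl to C10, aluminium to C1), which fixes the E geometry of C1=C10, and the derived alanate is hydroxymethylated by formaldehyde with retention to install C2.

Step 3
Reactants: 5 (E)-5-[(4-methoxybenzyl)oxy]-3-methylpent-2-en-1-ol
Product: 6 (E)-5-[(4-methoxybenzyl)oxy]-3-methylpent-2-enal
Conditions: MnO2 (activated, excess), CH2Cl2, rt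
Reagents that add atoms: none
Why: MnO2 oxidises the allylic alcohol chemoselectively to the enal without E/Z isomerisation or attack on the PMB ether.

Step 4
Reactants: 6 (E)-5-[(4-methoxybenzyl)oxy]-3-methylpent-2-enal; 7 2-methylallylmagnesium chloride
Product: 10 (S,E)-8-[(4-methoxybenzyl)oxy]-2,6-dimethylocta-1,5-dien-4-ol, via B-methallyldiisopinocampheylborane 8 (not isolated), via diisopinocampheylborinate 9 (not isolated)
Conditions: 7, (−)-Ipc2BOMe (from (+)-α-pinene), Et2O, −78 °C to rt; 6, −78 °C; then 3 M NaOH, 30% H2O2, 0 °C to rt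
Reagents that add atoms: none
Why: Brown asymmetric methallylboration through a six-membered chair transition state; the isopinocampheyl groups derived from (+)-α-pinene direct the methallyl group to the Si face of the aldehyde, which should set C2 as S, and oxidative work-up releases the alcohol.

Step 5
Reactants: 10 (S,E)-8-[(4-methoxybenzyl)oxy]-2,6-dimethylocta-1,5-dien-4-ol; 11 acryloyl chloride
Product: 12 (S,E)-8-[(4-methoxybenzyl)oxy]-2,6-dimethylocta-1,5-dien-4-yl acrylate
Conditions: iPr2NEt, DMAP (cat.), CH2Cl2, −20 to 0 °C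
Reagents that add atoms: none
Why: O-acylation of the secondary alcohol with acryloyl chloride supplies C5 and C6 as an acrylate tethered through O2, the precursor of a temporary ring.

Step 6
Reactants: 12 (S,E)-8-[(4-methoxybenzyl)oxy]-2,6-dimethylocta-1,5-dien-4-yl acrylate
Product: 13 (S)-6-{(E)-4-[(4-methoxybenzyl)oxy]-2-methylbut-1-en-1-yl}-4-methyl-5,6-dihydro-2H-pyran-2-one
Conditions: second-generation Grubbs catalyst (H2IMes)(PCy3)Cl2Ru=CHPh (5–10 mol%), CH2Cl2 (5 mM), 40 °C
Reagents that add atoms: none
Why: Ring-closing olefin metathesis between the acrylate and the 1,1-disubstituted alkene gives the six-membered unsaturated lactone, whose ring forces C3 and C6 cis on the new C4=C5 bond; closure onto the trisubstituted C1=C10 alkene would give a five-membered butenolide and should not compete.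

Step 7
Reactants: 13 (S)-6-{(E)-4-[(4-methoxybenzyl)oxy]-2-methylbut-1-en-1-yl}-4-methyl-5,6-dihydro-2H-pyran-2-one
Product: 14 (1R,4S,6R)-4-{(E)-4-[(4-methoxybenzyl)oxy]-2-methylbut-1-en-1-yl}-6-methyl-3,7-dioxabicyclo[4.1.0]heptan-2-one
Conditions: 30% H2O2, NaOH (0.3 equiv), MeOH, 0 °C; NaH2PO4 buffer on work-up
Reagents that add atoms: hydrogen peroxide, OO
Why: Weitz–Scheffer nucleophilic epoxidation of the unsaturated lactone; hydroperoxide adds to C4 by axial attack on the half-chair, anti to the pseudo-equatorial C2 substituent, so C2 relays to C4 (R) and C5 with the epoxide oxygen trans to the alkenyl group, and the electron-rich C1=C10 alkene is inert to the nucleophilic oxidant.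

Step 8
Reactants: 14 (1R,4S,6R)-4-{(E)-4-[(4-methoxybenzyl)oxy]-2-methylbut-1-en-1-yl}-6-methyl-3,7-dioxabicyclo[4.1.0]heptan-2-one
Product: 15 (1R,4S,6R)-4-{(E)-4-[(4-methoxybenzyl)oxy]-2-methylbut-1-en-1-yl}-6-methyl-3,7-dioxabicyclo[4.1.0]heptan-2-ol (lactol, both anomers)
Conditions: iBu2AlH (1.1 equiv), CH2Cl2, −78 °C; aq. KNaC4H4O6
Reagents that add atoms: none
Why: Partial reduction of the δ-lactone to the lactol at −78 °C, where the aluminium hemiacetal resists further reduction and the epoxide is not opened.

Step 9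
Reactants: 15 lactol; 16 1,3-dithiane
Product: 18 (S,E)-1-{(2R,3S)-3-[(R)-(1,3-dithian-2-yl)(hydroxy)methyl]-2-methyloxiran-2-yl}-6-[(4-methoxybenzyl)oxy]-4-methylhex-3-en-2-ol, via 2-lithio-1,3-dithiane 17 (not isolated)
Conditions: 16 (3.2 equiv), n-BuLi (3.0 equiv), THF, −30 °C; 15, −78 to −20 °C; H2O
Reagents that add atoms: none
Why: Corey–Seebach formyl-anion addition to the open hydroxy-aldehyde form of the lactol; Felkin–Anh attack anti to the C5–O bond of the cis-epoxy aldehyde should give the erythro carbinol, which is the C6 configuration of the target (R by CIP here because the dithiane carbon outranks C5).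

Step 10
Reactants: 18 dithianyl epoxy diol
Product: 19 C2,C6-bis(triethylsilyl) ether of 18 (2S,4R,5S,6R)
Conditions: Et3SiCl, imidazole, DMAP (cat.), DMF, 0 °C to rt
Reagents that add atoms: chlorotriethylsilane, CC[Si](Cl)(CC)CC
Why: Silylation of both secondary alcohols; triethylsilyl ethers are chosen because a silyloxy group at C6 cannot act as a leaving group or acyl donor in the key step and both are removed together under mild buffered fluoride at the end.

Step 11
Reactants: 19 bis(triethylsilyl) ether dithiane
Product: 20 (R)-2-[(triethylsilyl)oxy]-2-[(2S,3R)-3-{(S,E)-6-[(4-methoxybenzyl)oxy]-4-methyl-2-[(triethylsilyl)oxy]hex-3-en-1-yl}-3-methyloxiran-2-yl]acetaldehyde (C7 aldehyde)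
Conditions: MeI (excess), CaCO3, MeCN/H2O (9:1), 40 °C
Reagents that add atoms: water, O
Why: S-Alkylative hydrolysis of the dithiane under buffered neutral conditions unmasks the C7 aldehyde without opening the epoxide or cleaving the silyl and PMB ethers.

Step 12
Reactants: 20 C7 aldehyde; 21 methyl acrylate
Product: 22 Morita–Baylis–Hillman adduct: methyl 2-methylene-3-hydroxy ester (C7 carbinol as a mixture of epimers; 2S,4R,5S,6S)
Conditions: 21 (excess), DABCO (1 equiv), MeOH (cosolvent), rt, several days
Reagents that add atoms: none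
Why: Morita–Baylis–Hillman reaction; DABCO adds to methyl acrylate and the resulting enolate attacks the activated α-silyloxy aldehyde through C11, which joins C7 to C11 and brings in C12 and C13 (the C7 carbinol configuration is irrelevant because C7 becomes trigonal in the next step).

Step 13
Reactants: 22 Morita–Baylis–Hillman adduct
Product: 23 methyl (Z)-2-(bromomethyl)enoate: C13 bromide with C7=C11 double bond; C8 OPMB; C2 and C6 OSiEt3 (2S,4R,5S,6S)
Conditions: NBS, Me2S, CH2Cl2, 0 °C; then 22, 0 °C to rt
Reagents that add atoms: N-bromosuccinimide, O=C1CCC(=O)N1Br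
Why: Corey–Kim-type activation of the allylic alcohol followed by SN2′ attack of bromide at C13 transposes the alkene to C7=C11 and should give the thermodynamically preferred (Z)-2-(bromomethyl)enoate with C6 cis to CH2Br.

Step 14
Reactants: 23 PMB-protected allylic bromide
Product: 24 C8 primary alcohol of 23 (2S,4R,5S,6S; 1(10)E; 7(11)Z)
Conditions: DDQ (1.3 equiv), CH2Cl2/pH 7 phosphate buffer (10:1), 0 °C
Reagents that add atoms: none
Why: Oxidative cleavage of the PMB ether by DDQ through the benzylic oxocarbenium ion frees the C8 alcohol and leaves silyl ethers, epoxide, alkenes and the allylic bromide untouched under buffered conditions.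

Step 15
Reactants: 24 C8 primary alcohol
Product: 25 open-chain C8 aldehyde/C13 allylic bromide (2S,4R,5S,6S; 1(10)E; 7(11)Z)
Conditions: Dess–Martin periodinane (1.5 equiv), NaHCO3, CH2Cl2, 0 °C; used at once
Reagents that add atoms: none
Why: Dess–Martin oxidation under buffered conditions gives the β,γ-unsaturated C8 aldehyde without migration of the C1=C10 double bond into conjugation; the aldehyde is used at once.

Step 16
Reactants: 25 open-chain C8 aldehyde/C13 allylic bromide
Product: 28 (2S,4R,5S,6S,7R,8R)-2,6-bis[(triethylsilyl)oxy]-4,5-epoxygermacra-1(10)E,11(13)-dien-12,8-olide, via allylchromium dichloride 26 (not isolated), via chromium alkoxide 27 (not isolated)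
Conditions: CrCl2 (8 equiv), THF, rt; 25 added by syringe pump over 12 h to a final concentration of about 2 mM
Reagents that add atoms: none
Why: Two single-electron transfers from divalent chromium turn the allylic bromide into the allylchromium 26 (trivalent chromium on C13), which adds through its γ-carbon C7 to the C8 aldehyde in a closed six-membered chair transition state and so forms the C7–C8 bond. The closest known reaction type is the Nozaki–Hiyama (Barbier-type) intramolecular allylation of an aldehyde by a 2-(bromomethyl)acrylate, which is established for closing medium and large carbocycles that carry an α-methylene lactone. The C–C bond formation closes the ten-membered carbocycle in a 10-exo-trig mode (the C8=O bond stays outside the new ring) and the chromium alkoxide 27 then closes the γ-lactone by 5-exo-trig acyl substitution at the C12 ester with loss of methanol. C8 is controlled relative to C7 by the Z geometry of the allyl unit (C6 cis to C13 and kept there because C6 avoids the in-plane ester): C6 sits axial and the C9 chain equatorial in the chair, which gives the syn adduct and hence the cis-fused lactone (8R). C7 is controlled by C6: A(1,3) strain with C13 holds the C6–H bond in the allyl plane, the OSiEt3 group and the C5 arm then lie on opposite faces, and the aldehyde should attack anti to the silyloxy group on the face that carries the C5 arm of the closing ring, which gives 7R. The step needs intramolecular to win over intermolecular allylation (slow addition to excess CrCl2 at about 2 mM, helped by the E-C1=C10 alkene and the cis-epoxide as turn elements), γ- over α-attack (inherent to allylchromium reagents) and no 1,4-elimination or acyl transfer from the C6 oxygen (secured by the silyl ether there), while esters, epoxide and silyl ethers are inert to CrCl2.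

Step 17
Reactants: 28 bis(triethylsilyl) lactone
Product: 29 (2S,4R,5S,6S,7S,8R)-2,6-dihydroxy-4,5-epoxygermacra-1(10)E,11(13)-dien-12,8-olide (same spatial arrangement as 28)
Conditions: HF·pyridine, pyridine, THF, 0 °C
Reagents that add atoms: none
Why: Fluoride-mediated cleavage of both triethylsilyl ethers under pyridine-buffered conditions, mild enough to avoid acid-triggered transannular attack of the C1=C10 alkene on the epoxide and conjugate addition to the methylene lactone.

Step 18
Reactants: 29 diol lactone
Product: 30 CNP0270851.1, (2S,4R,5S,6S,7R,8R)-2,6-diacetoxy-4,5-epoxygermacra-1(10)E,11(13)-dien-12,8-olide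
Conditions: Ac2O, DMAP (cat.), pyridine, CH2Cl2, 0 °C to rt
Reagents that add atoms: acetic anhydride, CC(=O)OC(C)=O
Why: DMAP-catalysed acetylation of the C2 and C6 hydroxyl groups gives the diacetate without base strong enough to cause translactonisation or Payne rearrangement.

Compound list
1 | but-3-yn-1-ol | C#CCCO | starting material
2 | 1-[(but-3-yn-1-yloxy)methyl]-4-methoxybenzene | C#CCCOCc1ccc(OC)cc1 | intermediate
3 | (E)-{4-[(4-methoxybenzyl)oxy]-2-methylbut-1-en-1-yl}dimethylalane (formed in the flask) | COc1ccc(COCC/C(C)=C/[Al](C)C)cc1 | intermediate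
4 | lithium (E)-butyl{4-[(4-methoxybenzyl)oxy]-2-methylbut-1-en-1-yl}dimethylalanate (formed in the flask) | COc1ccc(COCC/C(C)=C/[Al-](C)(C)CCCC)cc1.[Li+] | intermediate
5 | (E)-5-[(4-methoxybenzyl)oxy]-3-methylpent-2-en-1-ol | COc1ccc(COCC/C(C)=C/CO)cc1 | intermediate
6 | (E)-5-[(4-methoxybenzyl)oxy]-3-methylpent-2-enal | COc1ccc(COCC/C(C)=C/C=O)cc1 | intermediate
7 | 2-methylallylmagnesium chloride | C=C(C)C[Mg]Cl | starting material
8 | (−)-B-(2-methylallyl)diisopinocampheylborane (formed in the flask) | C=C(C)CB([C@@H]1C[C@@H]2C[C@H]([C@H]1C)C2(C)C)[C@@H]1C[C@@H]2C[C@H]([C@H]1C)C2(C)C | intermediate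
9 | diisopinocampheylborinate ester of 10 (formed in the flask) | COc1ccc(COCC/C(C)=C/[C@@H](OB([C@@H]2C[C@@H]3C[C@H]([C@H]2C)C3(C)C)[C@@H]2C[C@@H]3C[C@H]([C@H]2C)C3(C)C)CC(C)=C)cc1 | intermediate
10 | (S,E)-8-[(4-methoxybenzyl)oxy]-2,6-dimethylocta-1,5-dien-4-ol | COc1ccc(COCC/C(C)=C/[C@@H](O)CC(C)=C)cc1 | intermediate
11 | acryloyl chloride | C=CC(=O)Cl | starting material
12 | (S,E)-8-[(4-methoxybenzyl)oxy]-2,6-dimethylocta-1,5-dien-4-yl acrylate | COc1ccc(COCC/C(C)=C/[C@@H](OC(=O)C=C)CC(C)=C)cc1 | intermediate
13 | (S)-6-{(E)-4-[(4-methoxybenzyl)oxy]-2-methylbut-1-en-1-yl}-4-methyl-5,6-dihydro-2H-pyran-2-one | COc1ccc(COCC/C(C)=C/[C@@H]2CC(C)=CC(=O)O2)cc1 | intermediate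
14 | (1R,4S,6R)-4-{(E)-4-[(4-methoxybenzyl)oxy]-2-methylbut-1-en-1-yl}-6-methyl-3,7-dioxabicyclo[4.1.0]heptan-2-one | COc1ccc(COCC/C(C)=C/[C@@H]2C[C@@]3(C)O[C@H]3C(=O)O2)cc1 | intermediate
15 | (1R,4S,6R)-4-{(E)-4-[(4-methoxybenzyl)oxy]-2-methylbut-1-en-1-yl}-6-methyl-3,7-dioxabicyclo[4.1.0]heptan-2-ol (lactol, both anomers) | COc1ccc(COCC/C(C)=C/[C@@H]2C[C@@]3(C)O[C@H]3C(O)O2)cc1 | intermediate
16 | 1,3-dithiane | C1CSCSC1 | starting material
17 | 2-lithio-1,3-dithiane (formed in the flask) | [Li]C1SCCCS1 | intermediate
18 | (S,E)-1-{(2R,3S)-3-[(R)-(1,3-dithian-2-yl)(hydroxy)methyl]-2-methyloxiran-2-yl}-6-[(4-methoxybenzyl)oxy]-4-methylhex-3-en-2-ol | COc1ccc(COCC/C(C)=C/[C@@H](O)C[C@@]2(C)O[C@H]2[C@@H](O)C2SCCCS2)cc1 | intermediate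
19 | C2,C6-bis(triethylsilyl) ether of 18 | COc1ccc(COCC/C(C)=C/[C@@H](O[Si](CC)(CC)CC)C[C@@]2(C)O[C@H]2[C@@H](O[Si](CC)(CC)CC)C2SCCCS2)cc1 | intermediate
20 | (R)-2-[(triethylsilyl)oxy]-2-[(2S,3R)-3-{(S,E)-6-[(4-methoxybenzyl)oxy]-4-methyl-2-[(triethylsilyl)oxy]hex-3-en-1-yl}-3-methyloxiran-2-yl]acetaldehyde | COc1ccc(COCC/C(C)=C/[C@@H](O[Si](CC)(CC)CC)C[C@@]2(C)O[C@H]2[C@@H](O[Si](CC)(CC)CC)C=O)cc1 | intermediate
21 | methyl acrylate | C=CC(=O)OC | starting material
22 | Morita–Baylis–Hillman adduct of 20 (methyl 2-methylene-3-hydroxy ester; C7 epimers) | COc1ccc(COCC/C(C)=C/[C@@H](O[Si](CC)(CC)CC)C[C@@]2(C)O[C@H]2[C@@H](O[Si](CC)(CC)CC)C(O)C(=C)C(=O)OC)cc1 | intermediate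
23 | methyl (Z)-2-(bromomethyl)enoate with C8 OPMB and C2,C6 OSiEt3 (2S,4R,5S,6S) | COc1ccc(COCC/C(C)=C/[C@@H](O[Si](CC)(CC)CC)C[C@@]2(C)O[C@H]2[C@@H](O[Si](CC)(CC)CC)/C=C(\CBr)C(=O)OC)cc1 | intermediate
24 | C8 primary alcohol of 23 | OCC/C(C)=C/[C@@H](O[Si](CC)(CC)CC)C[C@@]1(C)O[C@H]1[C@@H](O[Si](CC)(CC)CC)/C=C(\CBr)C(=O)OC | intermediate
25 | open-chain C8 aldehyde/C13 allylic bromide | O=CC/C(C)=C/[C@@H](O[Si](CC)(CC)CC)C[C@@]1(C)O[C@H]1[C@@H](O[Si](CC)(CC)CC)/C=C(\CBr)C(=O)OC | intermediate
26 | allylchromium dichloride derived from 25 (formed in the flask) | O=CC/C(C)=C/[C@@H](O[Si](CC)(CC)CC)C[C@@]1(C)O[C@H]1[C@@H](O[Si](CC)(CC)CC)/C=C(\C[Cr](Cl)Cl)C(=O)OC | intermediate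
27 | chromium alkoxide of the ten-membered syn hydroxy ester (formed in the flask) | Cl[Cr](Cl)O[C@@H]1C/C(C)=C/[C@@H](O[Si](CC)(CC)CC)C[C@@]2(C)O[C@H]2[C@@H](O[Si](CC)(CC)CC)[C@@H]1C(=C)C(=O)OC | intermediate
28 | (2S,4R,5S,6S,7R,8R)-2,6-bis[(triethylsilyl)oxy]-4,5-epoxygermacra-1(10)E,11(13)-dien-12,8-olide | C=C1C(=O)O[C@@H]2C/C(C)=C/[C@@H](O[Si](CC)(CC)CC)C[C@@]3(C)O[C@H]3[C@@H](O[Si](CC)(CC)CC)[C@H]12 | intermediate
29 | (2S,4R,5S,6S,7S,8R)-2,6-dihydroxy-4,5-epoxygermacra-1(10)E,11(13)-dien-12,8-olide | C=C1C(=O)O[C@@H]2C/C(C)=C/[C@@H](O)C[C@@]3(C)O[C@H]3[C@@H](O)[C@H]12 | intermediate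
30 | CNP0270851.1, (2S,4R,5S,6S,7R,8R)-2,6-diacetoxy-4,5-epoxygermacra-1(10)E,11(13)-dien-12,8-olide | C=C1C(=O)O[C@@H]2C/C(C)=C/[C@@H](OC(C)=O)C[C@@]3(C)O[C@H]3[C@@H](OC(C)=O)[C@H]12 | target

Total step count: 18. Longest linear sequence: 18 steps (from 1).

Steps most likely to fail

Step 16 (key step). What may go wrong: loss of the syn (chair) preference under the strain of ten-membered ring closure, so that the aldehyde adds to give the C8 epimer, or intermolecular allylation. Fallback: starting from 25, the chromium closure is run as before and the trans-fused lactone that it then gives, the 8-epi lactone F1, is taken on. LiOH (THF/H2O, 0 °C) followed by careful acidification opens it to the 8-epi hydroxy acid F2. Mitsunobu lactonisation (PPh3, DIAD, THF) then closes the γ-lactone by intramolecular carboxylate displacement with inversion at C8, which returns to 28.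

Step 7. What may go wrong: the peroxide or hydroxide acting as a base (γ-deprotonation and β-elimination of the allylic lactone oxygen to a ring-opened trienoate), saponification that stops the conjugate addition, or insufficient facial bias on the 4-methyl lactone. Fallback: starting from 13, iBu2AlH (excess, CH2Cl2, −78 to 0 °C) reduces the lactone to the (S,2Z,6E)-9-[(4-methoxybenzyl)oxy]-3,7-dimethylnona-2,6-diene-1,5-diol F3. Sharpless asymmetric epoxidation of its primary (Z)-allylic alcohol (Ti(OiPr)4, L-(+)-diethyl tartrate, t-BuOOH, 4 Å sieves, CH2Cl2, −25 °C) sets the face by the reagent, as for nerol, and gives the (S,E)-1-[(2R,3S)-3-(hydroxymethyl)-2-methyloxiran-2-yl]-6-[(4-methoxybenzyl)oxy]-4-methylhex-3-en-2-ol F4. The secondary C2 allylic alcohol, which has a cis β-methyl group, is a slow substrate for this reagent. TEMPO/PhI(OAc)2 then oxidises the primary alcohol selectively and the resulting lactol on to the lactone, which returns to 14.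

Step 12. What may go wrong: slow addition to the hindered α-silyloxy aldehyde, with epimerisation at C6 or silyl migration under prolonged exposure to the amine base. Fallback: starting from 20, the preformed [1-(methoxycarbonyl)vinyl]diisobutylalane F5 (from methyl propiolate, iBu2AlH and N-methylmorpholine N-oxide in THF at 0 °C, by hydroalumination) is added to the aldehyde at 0 °C. It transfers the same α-acrylate unit without amine base and within hours, which returns to 22.

Further compounds
F1 | step 16 | 8-epi-28, trans-fused (2S,4R,5S,6S,7R,8S) bis(triethylsilyl) lactone | C=C1C(=O)O[C@H]2C/C(C)=C/[C@@H](O[Si](CC)(CC)CC)C[C@@]3(C)O[C@H]3[C@@H](O[Si](CC)(CC)CC)[C@H]12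
F2 | step 16 | 8-epi hydroxy acid (ring-opened F1) | O[C@H]1C/C(C)=C/[C@@H](O[Si](CC)(CC)CC)C[C@@]2(C)O[C@H]2[C@@H](O[Si](CC)(CC)CC)[C@@H]1C(=C)C(=O)O
F3 | step 7 | (S,2Z,6E)-9-[(4-methoxybenzyl)oxy]-3,7-dimethylnona-2,6-diene-1,5-diol | COc1ccc(COCC/C(C)=C/[C@@H](O)C/C(C)=C\CO)cc1
F4 | step 7 | (S,E)-1-[(2R,3S)-3-(hydroxymethyl)-2-methyloxiran-2-yl]-6-[(4-methoxybenzyl)oxy]-4-methylhex-3-en-2-ol | COc1ccc(COCC/C(C)=C/[C@@H](O)C[C@@]2(C)O[C@H]2CO)cc1
F5 | step 12 | [1-(methoxycarbonyl)vinyl]diisobutylalane | C=C(C(=O)OC)[Al](CC(C)C)CC(C)C
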